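The trap in repeating this run is to count on heat or on the time allowed for more product, so reckon first how far the enzyme gets before it is lost.

    free enzyme → unfolded enzyme (k1 = 1.8 × 10⁻⁴ s⁻¹, Ea1 = 241 kJ mol⁻¹)
    starting material + free enzyme → product + free enzyme, rate k2*[starting material]*[free enzyme]/(1 + ([starting material]/Km2) + ([product]/Kp2)) (Km2 = 2.4 mM, Kp2 = 8.1 mM, k2 = 2.0 × 10⁵ M⁻¹ s⁻¹, Ea2 = 31.0 kJ mol⁻¹)
    free enzyme + product → spent catalyst (k3 = 8.9 M⁻¹ s⁻¹, Ea3 = 57.0 kJ mol⁻¹)
    (constants at 37 °C)

| setting | teal | blue | grey |
|---|---|---|---|
| starting material | 20 mM | 20 mM | 20 mM |
| free enzyme | 0.58 µM | 0.58 µM | 0.58 µM |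
| temperature | 57 °C | 37 °C |  |
| time | 8.0 min | 8.0 min | 8.0 min |
| remark |  |  | at 57 °C until 6.0 min, from then on at 37 °C |

- constants are those at 37 °C; use the activation energies for any other temperature

- the flask that comes out highest in amount of product, in percent of the starting material charged, or "all alike" when all lie within 1.5 percentage points (teal / blue / grey / all alike)
- product at the end, in percent of the starting material charged, teal
- product at the end, in percent of the starting material charged, blue
- product at the end, in percent of the starting material charged, grey

Free enzyme makes product and is lost, each at a rate proportional to its own concentration, so dividing one rate by the other removes both that concentration and the time. For each unit of product made, the free enzyme lost is (attack constant × c(product) + unfolding constant) × drag / making constant. The drag is the denominator of the rate law divided by c(starting material). Hold the drag fixed and add up from zero product. The summed loss is then drag / making constant × (0.5 × attack constant × reach × reach + unfolding constant × reach), and you set this equal to the charge of free enzyme and solve for the reach.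

At the start the drag is 0.467 mM⁻¹. With it, blue at 37 °C reaches 7.45 mM. From 37 °C to 57 °C unfolding speeds up 290-fold, attack 3.8-fold and making 2.1-fold, so loss gains on making. Teal then reaches 4.19 mM.

The weak link is the fixed drag, which grows as starting material falls. The loss also grows with product, so read the drag at 2/3 of the reach instead. That gives 0.524 mM⁻¹ for blue and 0.495 mM⁻¹ for teal.

Blue now reaches 7.03 mM, or 35.2 % of the charge. Teal gives 4.04 mM, or 20.2 %. This is the reach, the product concentration at which the summed loss equals the charge of free enzyme; per enzyme it is the total turnover number.

Unfolding by itself halves free enzyme at 57 °C in 0.223 min, far shorter than the 6.0 min before grey is cooled. So I give grey the reach of teal.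

The forecast says blue comes out highest, with teal 20.2 %, blue 35.2 % and grey 20.2 %, since “heat speeds the loss far more than the conversion”.

The simulation puts blue highest, with teal 20.3 %, blue 35.2 % and grey 20.3 %; blue already stands at 35.2 % product after 4.00 min, and a tenfold time changes nothing in blue. Now take grey's neighbour with 34 mM of starting material. Reading the drag at 2/3 of teal's reach of 4.04 mM gives 0.459 mM⁻¹. Its reach is then 4.23 mM, which is 12.4 % of its charge. That neighbour flask ends with 87.5 % of its starting material left and 12.5 % as product.

(The constants are those of an exercise; the rest is arithmetic.)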